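**Retrosynthetic overview**
1. Target 14 ⇐ hexamethoxyflavone 13 by chelation-controlled cleavage of the 5-O-methyl group (last step).
2. 13 ⇐ C2–C1′ bond: the chromone C2, normally an electrophilic β-carbon, is used as a nucleophile (C2-zinc reagent 11, a β-acylvinyl, homoenolate-type anion) and joined to the C–Br carbon of 2-bromo-5-methoxyphenol 10.
3. 3-Methoxychromone 9 ⇐ hydroxy ketone 7 plus DMF-DMA as the C2 carbon (pyranone ring closure).
4. 7 ⇐ pentamethoxybenzene 4 plus methoxyacetyl chloride 5 (C4, C3 and the 3-OMe); 4 ⇐ 2,6-dimethoxy-1,4-benzoquinone 1 (fifth oxygen by Thiele–Winter acetoxylation).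
5. Ring order: A ring from 1, C ring closed in step 4, B ring attached in step 5.

Assumption: the target has no stereocentre and no stereogenic double bond, so there is no enantiomer to select; the only stereodescriptor in the route is the Z enaminone 8, whose geometry does not affect the outcome.

**Step 1**
Reactants: 1 2,6-dimethoxy-1,4-benzoquinone
Product: 2 3,5-dimethoxybenzene-1,2,4-triyl triacetate
Conditions: Ac2O, cat. conc. H2SO4, 25–40 °C, 48 h; ice-water
Reagents that add atoms: acetic anhydride, CC(=O)OC(C)=O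
Why: Thiele–Winter acetoxylation: acid-catalysed conjugate addition of acetate to the only unsubstituted quinone position, then aromatisation and O-acetylation, gives the penta-oxygenated benzene.

**Step 2**
Reactants: 2 3,5-dimethoxybenzene-1,2,4-triyl triacetate
Product: 4 pentamethoxybenzene, via 3,5-dimethoxybenzene-1,2,4-triol 3 (not isolated)
Conditions: Me2SO4 (6 eq), 20 % aq NaOH, MeOH, cat. Na2S2O4, N2, 0 → 60 °C
Reagents that add atoms: dimethyl sulfate, COS(=O)(=O)OC
Why: One-pot saponification and Williamson O-methylation under nitrogen traps the air-sensitive triol as it forms.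

**Step 3**
Reactants: 4 pentamethoxybenzene; 5 methoxyacetyl chloride
Product: 7 1-(2-hydroxy-3,4,5,6-tetramethoxyphenyl)-2-methoxyethan-1-one, via pentamethoxyphenyl methoxymethyl ketone 6 (not isolated)
Conditions: 5 (1.2 eq), AlCl3 (2.5 eq), Et2O/CH2Cl2, 0 °C → rt; 1 M HCl work-up
Reagents that add atoms: none
Why: Friedel–Crafts acylation at the single free ring position, followed by chelation-controlled AlCl3 cleavage of one of the two equivalent ortho methyl ethers; the aluminium phenoxide chelate then protects the second ortho-OMe.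

**Step 4**
Reactants: 7 1-(2-hydroxy-3,4,5,6-tetramethoxyphenyl)-2-methoxyethan-1-one
Product: 9 3,5,6,7,8-pentamethoxy-4H-chromen-4-one, via dimethylamino enaminone 8 (not isolated)
Conditions: DMF-DMA (3 eq), PhMe, 100 °C; then conc. HCl, CH2Cl2, 40 °C
Reagents that add atoms: N,N-dimethylformamide dimethyl acetal, COC(OC)N(C)C
Why: Enaminone chromone synthesis: the activated CH2 condenses with DMF-DMA, and the phenol closes the pyranone by addition–elimination with loss of dimethylamine.

**Step 5**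
Reactants: 9 3,5,6,7,8-pentamethoxy-4H-chromen-4-one; 10 2-bromo-5-methoxyphenol
Product: 13 2-(2-hydroxy-4-methoxyphenyl)-3,5,6,7,8-pentamethoxy-4H-chromen-4-one, via chromon-2-ylzinc chloride 11 (not isolated), via chloromagnesium 2-bromo-5-methoxyphenoxide 12 (not isolated)
Conditions: 9: TMPZnCl·LiCl (1.2 eq), MgCl2 (1.2 eq), THF, 25 °C, 1 h; 10 (1.3 eq): MeMgCl (1.3 eq), THF, 0 °C; combine, Pd(OAc)2 (3 mol %), SPhos (6 mol %), THF, 50 °C; 1 M HCl work-up
Reagents that add atoms: none
Why: Directed zincation with a TMP-zinc amide removes the only pyranone C–H (C2, acidified by O1, the 3-OMe and the Mg-complexed C4=O), turning the normally electrophilic chromone β-carbon into a β-acylvinyl (homoenolate-type, d3) nucleophile that Negishi cross-coupling joins to the electrophilic C–Br carbon of the pre-formed phenoxide; no stereocentre is created.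

**Step 6**
Reactants: 13 2-(2-hydroxy-4-methoxyphenyl)-3,5,6,7,8-pentamethoxy-4H-chromen-4-one
Product: 14 5,2'-dihydroxy-3,6,7,8,4'-pentamethoxyflavone
Conditions: BCl3 (2.5 eq, 1 M in CH2Cl2), CH2Cl2, −78 → 0 °C; MeOH then aq NaHCO3
Reagents that add atoms: none
Why: Chelation-controlled Lewis-acid demethylation: the six-membered O4···B···O5 chelate activates only the peri 5-OMe, so the 3-, 6-, 7-, 8- and 4'-OMe groups survive at or below 0 °C.

**Compound list**
1 | 2,6-dimethoxy-1,4-benzoquinone | COC1=CC(=O)C=C(OC)C1=O | starting material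
2 | 3,5-dimethoxybenzene-1,2,4-triyl triacetate | COc1cc(OC(C)=O)c(OC(C)=O)c(OC)c1OC(C)=O | intermediate
3 | 3,5-dimethoxybenzene-1,2,4-triol | COc1cc(O)c(O)c(OC)c1O | intermediate
4 | pentamethoxybenzene | COc1cc(OC)c(OC)c(OC)c1OC | intermediate
5 | methoxyacetyl chloride | COCC(Cl)=O | starting material
6 | 2-methoxy-1-(2,3,4,5,6-pentamethoxyphenyl)ethan-1-one | COCC(=O)c1c(OC)c(OC)c(OC)c(OC)c1OC | intermediate
7 | 1-(2-hydroxy-3,4,5,6-tetramethoxyphenyl)-2-methoxyethan-1-one | COCC(=O)c1c(O)c(OC)c(OC)c(OC)c1OC | intermediate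
8 | (Z)-3-(dimethylamino)-1-(2-hydroxy-3,4,5,6-tetramethoxyphenyl)-2-methoxyprop-2-en-1-one | CO/C(=C\N(C)C)C(=O)c1c(O)c(OC)c(OC)c(OC)c1OC | intermediate
9 | 3,5,6,7,8-pentamethoxy-4H-chromen-4-one | COc1coc2c(OC)c(OC)c(OC)c(OC)c2c1=O | intermediate
10 | 2-bromo-5-methoxyphenol | COc1ccc(Br)c(O)c1 | starting material
11 | (3,5,6,7,8-pentamethoxy-4-oxo-4H-chromen-2-yl)zinc chloride | COc1c([Zn]Cl)oc2c(OC)c(OC)c(OC)c(OC)c2c1=O | intermediate
12 | chloromagnesium 2-bromo-5-methoxyphenoxide | COc1ccc(Br)c(O[Mg]Cl)c1 | intermediate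
13 | 2-(2-hydroxy-4-methoxyphenyl)-3,5,6,7,8-pentamethoxy-4H-chromen-4-one | COc1ccc(-c2oc3c(OC)c(OC)c(OC)c(OC)c3c(=O)c2OC)c(O)c1 | intermediate
14 | 5,2'-dihydroxy-3,6,7,8,4'-pentamethoxyflavone | COc1ccc(-c2oc3c(OC)c(OC)c(OC)c(O)c3c(=O)c2OC)c(O)c1 | target

**Step count**
Total steps: 6. Longest linear sequence: 6 (1 → 2 → 4 → 7 → 9 → 13 → 14).

**Steps most likely to fail, with fallbacks**

Step 5 (C2-zincation and Negishi coupling with an unprotected halophenoxide). The phenoxide may protonate the zinc reagent or slow oxidative addition. The fallback sets out from 10 and rejoins the route at 14. Compound 10 is benzylated (BnBr, K2CO3, DMF) to 2-(benzyloxy)-1-bromo-4-methoxybenzene F1. F1 is coupled with zinc reagent 11, made from 9 as in step 5, under Pd(OAc)2/SPhos to give 2-[2-(benzyloxy)-4-methoxyphenyl]-3,5,6,7,8-pentamethoxy-4H-chromen-4-one F2. BCl3 in CH2Cl2 (−78 → 0 °C) then removes the benzyl ether and the 5-O-methyl group in one operation to give 14.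

Step 3 (Friedel–Crafts acylation with in-situ demethylation). Methoxyacetyl chloride can decarbonylate under AlCl3, and the demethylation may stop short or go too far. The fallback sets out from 4 and rejoins the route at 7. Compound 4 is lithiated at its only C–H (n-BuLi, TMEDA, THF, 0 °C) to (2,3,4,5,6-pentamethoxyphenyl)lithium F3. F3 is acylated with the Weinreb amide N,2-dimethoxy-N-methylacetamide to give ketone 6, now isolated. One equivalent of BCl3 (CH2Cl2, −78 → 0 °C) then cleaves one ortho-OMe of 6 under chelation control to give 7.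

Step 6 (selective 5-O-demethylation on the finished flavone). The 3-OMe or 6-OMe may also be cleaved in the presence of the 2'-phenol. The fallback sets out from 9 and rejoins the route at 14, moving the Lewis-acid step to the simple chromone and finishing by neutral hydrogenolysis. Compound 9 is treated with BCl3 to give 5-hydroxy-3,6,7,8-tetramethoxy-4H-chromen-4-one F4. F4 is benzylated (BnBr, K2CO3, DMF, 80 °C) to 5-(benzyloxy)-3,6,7,8-tetramethoxy-4H-chromen-4-one F5. F5 is zincated as in step 5 to [5-(benzyloxy)-3,6,7,8-tetramethoxy-4-oxo-4H-chromen-2-yl]zinc chloride F6. F6 is coupled with phenoxide 12 under Pd(OAc)2/SPhos to give 5-(benzyloxy)-2-(2-hydroxy-4-methoxyphenyl)-3,6,7,8-tetramethoxy-4H-chromen-4-one F7. H2 with Pd/C in EtOAc removes the benzyl group to give 14.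

**Further compounds**
F1 | step 5 | 2-(benzyloxy)-1-bromo-4-methoxybenzene | COc1ccc(Br)c(OCc2ccccc2)c1
F2 | step 5 | 2-[2-(benzyloxy)-4-methoxyphenyl]-3,5,6,7,8-pentamethoxy-4H-chromen-4-one | COc1ccc(-c2oc3c(OC)c(OC)c(OC)c(OC)c3c(=O)c2OC)c(OCc2ccccc2)c1
F3 | step 3 | (2,3,4,5,6-pentamethoxyphenyl)lithium | [Li]c1c(OC)c(OC)c(OC)c(OC)c1OC
F4 | step 6 | 5-hydroxy-3,6,7,8-tetramethoxy-4H-chromen-4-one | COc1coc2c(OC)c(OC)c(OC)c(O)c2c1=O
F5 | step 6 | 5-(benzyloxy)-3,6,7,8-tetramethoxy-4H-chromen-4-one | COc1coc2c(OC)c(OC)c(OC)c(OCc3ccccc3)c2c1=O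
F6 | step 6 | [5-(benzyloxy)-3,6,7,8-tetramethoxy-4-oxo-4H-chromen-2-yl]zinc chloride | COc1c([Zn]Cl)oc2c(OC)c(OC)c(OC)c(OCc3ccccc3)c2c1=O
F7 | step 6 | 5-(benzyloxy)-2-(2-hydroxy-4-methoxyphenyl)-3,6,7,8-tetramethoxy-4H-chromen-4-one | COc1ccc(-c2oc3c(OC)c(OC)c(OC)c(OCc4ccccc4)c3c(=O)c2OC)c(O)c1
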